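The seven-membered ring is disconnected across C3a–C8a and C5–C6 into an oxyallyl unit (C3a–C4–C5) and a diene (C6–C7–C8–C8a). The feature exploited is the oxygen pattern at C3 and C4: a tertiary hydroxyl on the cyclopentane carbon next to the ring-fusion carbon C3a, and an oxygenated C4, are what an epoxy enol silane leaves behind when it reacts as an oxyallyl cation. An intramolecular (4+3) cycloaddition of the open-chain epoxy enol silane 14, which carries an (E,E)-diene three atoms away from the oxirane, therefore closes the five- and seven-membered rings at once, sets C3a and the quaternary C8a, and unveils the C3 hydroxyl and the C4 ketone.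

Key step: step 12

Remark: azulene numbering is used for the bicyclic compounds (C1 acetoxy carbon, C3 isopropyl carbinol carbon, C3a ring-fusion CH, C4 anisoyloxy carbon, C6 methyl-bearing alkene carbon, C8 carbinol carbon, C8a methyl-bearing ring-fusion carbon); crotonaldehyde is taken as its E isomer.

Step 1
Reactants: 1 (E)-but-2-enal; 2 2-(triphenylphosphoranylidene)propanal
Product: 3 (2E,4E)-2-methylhexa-2,4-dienal
Conditions: toluene, 80 °C
Reagents that add atoms: none
Why: Wittig olefination with the formyl-stabilised ylide is E-selective, and the α-methyl dienal formed is less electrophilic than crotonaldehyde, so a single homologation should occur.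

Step 2
Reactants: 3 (2E,4E)-2-methylhexa-2,4-dienal
Product: 4 (4S,5E,7E)-5-methylnona-5,7-dien-1-yn-4-ol
Conditions: allenylboronic acid pinacol ester, (S)-TRIP (5 mol %), 4 Å molecular sieves, toluene, 0 °C; aqueous work-up
Reagents that add atoms: allenylboronic acid pinacol ester, C=C=CB1OC(C)(C)C(C)(C)O1
Why: Chiral phosphoric acid catalysed propargylation through a closed six-membered SE2′ transition state, with the catalyst enantiomer chosen to direct the propargyl group to the Si face of the aldehyde (expected to be the (S)-configured 3,3′-bis(2,4,6-triisopropylphenyl)binaphthyl hydrogen phosphate by analogy with aryl and alkenyl aldehydes, the antipode being used otherwise), which sets the (S)-carbinol that becomes C1.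

Step 3
Reactants: 4 (4S,5E,7E)-5-methylnona-5,7-dien-1-yn-4-ol
Product: 5 triethyl{[(4S,5E,7E)-5-methylnona-5,7-dien-1-yn-4-yl]oxy}silane
Conditions: Et3SiCl, imidazole, CH2Cl2, 0 °C
Reagents that add atoms: chlorotriethylsilane, CC[Si](Cl)(CC)CC
Why: Standard silylation of a secondary alcohol; the triethylsilyl ether should survive the organometallic and oxidation steps and is removed later together with the tertiary silyl ether.

Step 4
Reactants: 5 triethyl{[(4S,5E,7E)-5-methylnona-5,7-dien-1-yn-4-yl]oxy}silane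
Product: 7 methyl (5S,6E,8E)-6-methyl-5-(triethylsilyloxy)deca-6,8-dien-2-ynoate, via lithium acetylide 6 (not isolated)
Conditions: n-BuLi, THF, −78 °C; then ClCO2Me, −78 to 0 °C
Reagents that add atoms: n-butyllithium, [Li]CCCC (lithium of 6); methyl chloroformate, COC(=O)Cl
Why: Deprotonation of the terminal alkyne and C-acylation of the acetylide with a chloroformate is the standard alkynoate synthesis.

Step 5
Reactants: 7 methyl (5S,6E,8E)-6-methyl-5-(triethylsilyloxy)deca-6,8-dien-2-ynoate
Product: 8 methyl (2E,5S,6E,8E)-6-methyl-3-(propan-2-yl)-5-(triethylsilyloxy)deca-2,6,8-trienoate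
Conditions: iPrMgCl (2.2 equiv), CuI (1.1 equiv), THF, −78 °C; then 7; MeOH then aq. NH4Cl at −78 °C
Reagents that add atoms: isopropylmagnesium chloride, CC(C)[Mg]Cl
Why: Conjugate addition of the diisopropylcuprate to the alkynoate is a syn carbocupration at low temperature, and protonation of the vinylcopper with retention places the isopropyl group cis to H-2, so the chain CH2 ends cis to the ester (2E).

Step 6
Reactants: 8 methyl (2E,5S,6E,8E)-6-methyl-3-(propan-2-yl)-5-(triethylsilyloxy)deca-2,6,8-trienoate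
Product: 9 (2E,5S,6E,8E)-6-methyl-3-(propan-2-yl)-5-(triethylsilyloxy)deca-2,6,8-trien-1-ol
Conditions: iBu2AlH (2.5 equiv), CH2Cl2, −78 °C; aq. potassium sodium tartrate
Reagents that add atoms: none
Why: 1,2-Reduction of the conjugated ester by DIBAL-H should give the allylic alcohol without touching the alkene geometry or the silyl ether.

Step 7
Reactants: 9 (2E,5S,6E,8E)-6-methyl-3-(propan-2-yl)-5-(triethylsilyloxy)deca-2,6,8-trien-1-ol
Product: 10 [(2R,3R)-3-[(2S,3E,5E)-3-methyl-2-(triethylsilyloxy)hepta-3,5-dien-1-yl]-3-(propan-2-yl)oxiran-2-yl]methanol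
Conditions: Ti(OiPr)4, D-(−)-diisopropyl tartrate, t-BuOOH, 4 Å molecular sieves, CH2Cl2, −20 °C
Reagents that add atoms: tert-butyl hydroperoxide, CC(C)(C)OO
Why: Sharpless asymmetric epoxidation is directed by the allylic hydroxyl and leaves the diene untouched, and the D-(−)-tartrate (the antipode of the ligand that gives (2S,3S)-epoxygeraniol) should give the (2R,3R)-oxirane stereospecifically from the E-alkene, which fixes the C3 carbinol configuration and the C–O bond later displaced at C3a.

Step 8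
Reactants: 10 [(2R,3R)-3-[(2S,3E,5E)-3-methyl-2-(triethylsilyloxy)hepta-3,5-dien-1-yl]-3-(propan-2-yl)oxiran-2-yl]methanol
Product: 11 (2S,3R)-3-[(2S,3E,5E)-3-methyl-2-(triethylsilyloxy)hepta-3,5-dien-1-yl]-3-(propan-2-yl)oxirane-2-carbaldehyde
Conditions: Dess–Martin periodinane, NaHCO3, CH2Cl2, 0 °C
Reagents that add atoms: none
Why: Buffered Dess–Martin oxidation of the primary epoxy alcohol should give the epoxy aldehyde without opening the oxirane.

Step 9
Reactants: 11 (2S,3R)-3-[(2S,3E,5E)-3-methyl-2-(triethylsilyloxy)hepta-3,5-dien-1-yl]-3-(propan-2-yl)oxirane-2-carbaldehyde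
Product: 12 1-[(2R,3R)-3-[(2S,3E,5E)-3-methyl-2-(triethylsilyloxy)hepta-3,5-dien-1-yl]-3-(propan-2-yl)oxiran-2-yl]ethan-1-ol (both carbinol epimers)
Conditions: MeMgBr, THF, −78 °C; aq. NH4Cl
Reagents that add atoms: methylmagnesium bromide, C[Mg]Br
Why: Grignard addition to the aldehyde at low temperature leaves the oxirane intact, and the new carbinol centre is of no consequence because it is oxidised in the next step.

Step 10
Reactants: 12 1-[(2R,3R)-3-[(2S,3E,5E)-3-methyl-2-(triethylsilyloxy)hepta-3,5-dien-1-yl]-3-(propan-2-yl)oxiran-2-yl]ethan-1-ol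
Product: 13 1-[(2S,3R)-3-[(2S,3E,5E)-3-methyl-2-(triethylsilyloxy)hepta-3,5-dien-1-yl]-3-(propan-2-yl)oxiran-2-yl]ethan-1-one
Conditions: Dess–Martin periodinane, NaHCO3, CH2Cl2, 0 °C to rt
Reagents that add atoms: none
Why: Dess–Martin oxidation of the secondary alcohol should give the epoxy methyl ketone under non-epimerising, buffered conditions.

Step 11
Reactants: 13 1-[(2S,3R)-3-[(2S,3E,5E)-3-methyl-2-(triethylsilyloxy)hepta-3,5-dien-1-yl]-3-(propan-2-yl)oxiran-2-yl]ethan-1-one
Product: 14 triethyl({1-[(2S,3R)-3-[(2S,3E,5E)-3-methyl-2-(triethylsilyloxy)hepta-3,5-dien-1-yl]-3-(propan-2-yl)oxiran-2-yl]ethenyl}oxy)silane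
Conditions: Et3SiOTf, Et3N, CH2Cl2, −78 to 0 °C
Reagents that add atoms: triethylsilyl trifluoromethanesulfonate, CC[Si](CC)(CC)OS(=O)(=O)C(F)(F)F
Why: Soft enolisation with silyl triflate and amine should silylate the methyl ketone on its methyl side, because deprotonation at the oxirane carbon is sterically and stereoelectronically disfavoured, giving the epoxy enol silane.

Step 12
Reactants: 14 triethyl({1-[(2S,3R)-3-[(2S,3E,5E)-3-methyl-2-(triethylsilyloxy)hepta-3,5-dien-1-yl]-3-(propan-2-yl)oxiran-2-yl]ethenyl}oxy)silane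
Product: 16 (1S,3R,3aR,6R,8aR)-1,3-dihydroxy-6,8a-dimethyl-3-(propan-2-yl)-2,3,3a,5,6,8a-hexahydroazulen-4(1H)-one, via bis(triethylsilyl) ether cycloadduct 15 (not isolated)
Conditions: Et3SiOTf (0.2 equiv), CH2Cl2, −78 °C; Et3N; then HF·pyridine, pyridine, THF, 0 °C to rt
Reagents that add atoms: none
Why: Catalytic triethylsilyl triflate silylates the oxirane oxygen, and the C–O bond at the carbon flanked by the enol silane is displaced with inversion by the trisubstituted diene terminus (5-exo with respect to the diene π bond, both oxirane carbons entering the five-membered ring); the resulting 1-methylallyl cation is then captured by the enol silane carbon in a 7-endo closure, after which silyl transfer releases the ketone and regenerates the catalyst. The closest known reaction type is the silyl triflate promoted intramolecular (4+3) cycloaddition of epoxy enol silanes, which behave as 2-silyloxyallyl cation equivalents toward tethered dienes such as furans, together with intramolecular oxyallyl cation–butadiene (4+3) cycloadditions that give hydroazulenones. C3a is controlled by the oxirane: backside attack transfers its configuration and places H-3a cis to the isopropyl group and C4 cis to the C3 oxygen. C8a is controlled by the extended transition state, in which the three-atom tether occupies the outside position of the E-configured diene terminus and the allyl unit points away from the diene, which gives the trans ring fusion; the C1 silyloxy group reinforces this by lying inside, anti to the incoming electrophile, so that the C8a methyl ends trans to it. C6 follows from suprafacial bonding to the (E,E)-diene, which places H-6 on the face of the C8a methyl as the last step requires. The selectivity needed is cleavage of the secondary, enol silane-flanked C–O bond and not of the tertiary one, which is secured by allylic stabilisation of the developing cation and by the tether, which can reach only that carbon in a five-membered ring; fluoride then removes both silyl ethers.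

Step 13
Reactants: 16 (1S,3R,3aR,6R,8aR)-1,3-dihydroxy-6,8a-dimethyl-3-(propan-2-yl)-2,3,3a,5,6,8a-hexahydroazulen-4(1H)-one
Product: 17 (1S,3R,3aR,6R,8aR)-3-hydroxy-6,8a-dimethyl-4-oxo-3-(propan-2-yl)-1,2,3,3a,4,5,6,8a-octahydroazulen-1-yl acetate
Conditions: Ac2O, pyridine, DMAP (cat.), CH2Cl2, 0 °C
Reagents that add atoms: acetic anhydride, CC(=O)OC(C)=O
Why: Acetylation should occur only at the secondary C1 hydroxyl because the tertiary C3 hydroxyl is not acylated under these conditions, and it removes the C1 hydroxyl as a competing director for the next step.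

Step 14
Reactants: 17 (1S,3R,3aR,6R,8aR)-3-hydroxy-6,8a-dimethyl-4-oxo-3-(propan-2-yl)-1,2,3,3a,4,5,6,8a-octahydroazulen-1-yl acetate
Product: 18 (1S,3R,3aS,4S,6R,8aR)-3,4-dihydroxy-6,8a-dimethyl-3-(propan-2-yl)-1,2,3,3a,4,5,6,8a-octahydroazulen-1-yl acetate
Conditions: Me4NBH(OAc)3, MeCN/AcOH (1:1), −20 °C to rt
Reagents that add atoms: none
Why: Evans–Saksena reduction, in which the tertiary C3 hydroxyl binds the triacetoxyborohydride and delivers hydride intramolecularly to the ketone face on which it sits, should give the anti-1,3-diol, that is the C4 hydroxyl cis to H-3a (4S).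

Step 15
Reactants: 18 (1S,3R,3aS,4S,6R,8aR)-3,4-dihydroxy-6,8a-dimethyl-3-(propan-2-yl)-1,2,3,3a,4,5,6,8a-octahydroazulen-1-yl acetate
Product: 19 (1S,3R,3aS,4S,6R,8aR)-1-(acetyloxy)-3-hydroxy-6,8a-dimethyl-3-(propan-2-yl)-1,2,3,3a,4,5,6,8a-octahydroazulen-4-yl 4-methoxybenzoate
Conditions: 4-MeOC6H4COCl, Et3N, DMAP, CH2Cl2, 0 °C to rt
Reagents that add atoms: 4-methoxybenzoyl chloride, COc1ccc(C(Cl)=O)cc1
Why: DMAP-catalysed acylation should take place at the only secondary alcohol, the tertiary C3 hydroxyl remaining free.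

Step 16
Reactants: 19 (1S,3R,3aS,4S,6R,8aR)-1-(acetyloxy)-3-hydroxy-6,8a-dimethyl-3-(propan-2-yl)-1,2,3,3a,4,5,6,8a-octahydroazulen-4-yl 4-methoxybenzoate
Product: 21 (1S,3R,3aS,4S,8S,8aS)-1-(acetyloxy)-3,8-dihydroxy-6,8a-dimethyl-3-(propan-2-yl)-1,2,3,3a,4,5,8,8a-octahydroazulen-4-yl 4-methoxybenzoate, via C8 hydroperoxide 20 (not isolated)
Conditions: O2, visible light, tetraphenylporphyrin (cat.), CH2Cl2, 0 °C; then PPh3
Reagents that add atoms: oxygen, O=O
Why: Schenck ene reaction of singlet oxygen with the C7=C8 alkene, in which the only allylic hydrogen is H-6 (C8a is quaternary) and lies on the face of the C8a methyl, should deliver oxygen suprafacially to C8 on that face with shift of the double bond to C6=C7, and triphenylphosphine then reduces the hydroperoxide to the (8S)-alcohol.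

Compound list
1 | (E)-but-2-enal (crotonaldehyde) | C/C=C/C=O | starting material
2 | 2-(triphenylphosphoranylidene)propanal | CC(C=O)=P(c1ccccc1)(c1ccccc1)c1ccccc1 | starting material
3 | (2E,4E)-2-methylhexa-2,4-dienal | O=C/C(C)=C/C=C/C | intermediate
4 | (4S,5E,7E)-5-methylnona-5,7-dien-1-yn-4-ol | C#CC[C@H](O)/C(C)=C/C=C/C | intermediate
5 | triethyl{[(4S,5E,7E)-5-methylnona-5,7-dien-1-yn-4-yl]oxy}silane | C#CC[C@H](O[Si](CC)(CC)CC)/C(C)=C/C=C/C | intermediate
6 | lithium acetylide of 5 | [Li]C#CC[C@H](O[Si](CC)(CC)CC)/C(C)=C/C=C/C | intermediate (not isolated)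
7 | methyl (5S,6E,8E)-6-methyl-5-(triethylsilyloxy)deca-6,8-dien-2-ynoate | COC(=O)C#CC[C@H](O[Si](CC)(CC)CC)/C(C)=C/C=C/C | intermediate
8 | methyl (2E,5S,6E,8E)-6-methyl-3-(propan-2-yl)-5-(triethylsilyloxy)deca-2,6,8-trienoate | COC(=O)/C=C(/C(C)C)C[C@H](O[Si](CC)(CC)CC)/C(C)=C/C=C/C | intermediate
9 | (2E,5S,6E,8E)-6-methyl-3-(propan-2-yl)-5-(triethylsilyloxy)deca-2,6,8-trien-1-ol | OC/C=C(/C(C)C)C[C@H](O[Si](CC)(CC)CC)/C(C)=C/C=C/C | intermediate
10 | [(2R,3R)-3-[(2S,3E,5E)-3-methyl-2-(triethylsilyloxy)hepta-3,5-dien-1-yl]-3-(propan-2-yl)oxiran-2-yl]methanol | OC[C@H]1O[C@@]1(C(C)C)C[C@H](O[Si](CC)(CC)CC)/C(C)=C/C=C/C | intermediate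
11 | (2S,3R)-3-[(2S,3E,5E)-3-methyl-2-(triethylsilyloxy)hepta-3,5-dien-1-yl]-3-(propan-2-yl)oxirane-2-carbaldehyde | O=C[C@H]1O[C@@]1(C(C)C)C[C@H](O[Si](CC)(CC)CC)/C(C)=C/C=C/C | intermediate
12 | 1-[(2R,3R)-3-[(2S,3E,5E)-3-methyl-2-(triethylsilyloxy)hepta-3,5-dien-1-yl]-3-(propan-2-yl)oxiran-2-yl]ethan-1-ol (both carbinol epimers) | CC(O)[C@H]1O[C@@]1(C(C)C)C[C@H](O[Si](CC)(CC)CC)/C(C)=C/C=C/C | intermediate
13 | 1-[(2S,3R)-3-[(2S,3E,5E)-3-methyl-2-(triethylsilyloxy)hepta-3,5-dien-1-yl]-3-(propan-2-yl)oxiran-2-yl]ethan-1-one | CC(=O)[C@H]1O[C@@]1(C(C)C)C[C@H](O[Si](CC)(CC)CC)/C(C)=C/C=C/C | intermediate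
14 | triethyl({1-[(2S,3R)-3-[(2S,3E,5E)-3-methyl-2-(triethylsilyloxy)hepta-3,5-dien-1-yl]-3-(propan-2-yl)oxiran-2-yl]ethenyl}oxy)silane | C=C(O[Si](CC)(CC)CC)[C@H]1O[C@@]1(C(C)C)C[C@H](O[Si](CC)(CC)CC)/C(C)=C/C=C/C | intermediate
15 | (1S,3R,3aR,6R,8aR)-6,8a-dimethyl-3-(propan-2-yl)-1,3-bis(triethylsilyloxy)-2,3,3a,5,6,8a-hexahydroazulen-4(1H)-one | O=C1C[C@@H](C)C=C[C@@]2(C)[C@@H](O[Si](CC)(CC)CC)C[C@@](O[Si](CC)(CC)CC)(C(C)C)[C@H]12 | intermediate (not isolated)
16 | (1S,3R,3aR,6R,8aR)-1,3-dihydroxy-6,8a-dimethyl-3-(propan-2-yl)-2,3,3a,5,6,8a-hexahydroazulen-4(1H)-one | O=C1C[C@@H](C)C=C[C@@]2(C)[C@@H](O)C[C@@](O)(C(C)C)[C@H]12 | intermediate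
17 | (1S,3R,3aR,6R,8aR)-3-hydroxy-6,8a-dimethyl-4-oxo-3-(propan-2-yl)-1,2,3,3a,4,5,6,8a-octahydroazulen-1-yl acetate | O=C1C[C@@H](C)C=C[C@@]2(C)[C@@H](OC(C)=O)C[C@@](O)(C(C)C)[C@H]12 | intermediate
18 | (1S,3R,3aS,4S,6R,8aR)-3,4-dihydroxy-6,8a-dimethyl-3-(propan-2-yl)-1,2,3,3a,4,5,6,8a-octahydroazulen-1-yl acetate | O[C@H]1C[C@@H](C)C=C[C@@]2(C)[C@@H](OC(C)=O)C[C@@](O)(C(C)C)[C@H]12 | intermediate
19 | (1S,3R,3aS,4S,6R,8aR)-1-(acetyloxy)-3-hydroxy-6,8a-dimethyl-3-(propan-2-yl)-1,2,3,3a,4,5,6,8a-octahydroazulen-4-yl 4-methoxybenzoate | COc1ccc(C(=O)O[C@H]2C[C@@H](C)C=C[C@@]3(C)[C@@H](OC(C)=O)C[C@@](O)(C(C)C)[C@H]23)cc1 | intermediate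
20 | (1S,3R,3aS,4S,8S,8aR)-1-(acetyloxy)-8-hydroperoxy-3-hydroxy-6,8a-dimethyl-3-(propan-2-yl)-1,2,3,3a,4,5,8,8a-octahydroazulen-4-yl 4-methoxybenzoate | COc1ccc(C(=O)O[C@H]2CC(C)=C[C@H](OO)[C@@]3(C)[C@@H](OC(C)=O)C[C@@](O)(C(C)C)[C@H]23)cc1 | intermediate (not isolated)
21 | (1S,3R,3aS,4S,8S,8aS)-1-(acetyloxy)-3,8-dihydroxy-6,8a-dimethyl-3-(propan-2-yl)-1,2,3,3a,4,5,8,8a-octahydroazulen-4-yl 4-methoxybenzoate (CNP0261832.1) | COc1ccc(C(=O)O[C@H]2CC(C)=C[C@H](O)[C@@]3(C)[C@@H](OC(C)=O)C[C@@](O)(C(C)C)[C@H]23)cc1 | target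

Total step count: 16. Longest linear sequence: 16 steps (from 1 to 21).

Steps most likely to fail

Step 12 (key step). What may go wrong is ionisation of the oxirane at its tertiary carbon followed by a 1,2-shift, interruption of the cascade after the first C–C bond (proton loss from the allyl cation or capture by the enol silane oxygen), or erosion of the trans ring fusion. The fallback generates the oxyallyl cation by base from an α-chloro ketone instead of by Lewis acid from the epoxide. It sets out from epoxy ketone 13: SmI2 (THF/MeOH, −90 °C) should cleave the C–O bond α to the ketone and give the tertiary β-hydroxy ketone F1; Et3SiOTf and 2,6-lutidine should give the bis(triethylsilyl) ether F2; kinetic deprotonation on the methyl side (LDA, THF, −78 °C) and chlorination with TsCl should give the chloromethyl ketone F3. Et3N and LiClO4 in Et2O should then enolise F3 toward C3a, expel chloride and let the oxyallyl cation undergo the same intramolecular (4+3) cycloaddition, which returns to the route at cycloadduct 15 (desilylated to 16 as in step 12). In this variant C3a is no longer fixed by the oxirane and rests on the transition-state preference alone.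

Step 16. What may go wrong is a sluggish ene reaction of the 1,2-disubstituted cycloheptene with singlet oxygen, so that conversion stays low or the sensitiser bleaches first. The fallback replaces the ene reaction by an epoxide-based allylic transposition with a later correction at C8. It sets out from 19: mCPBA (CH2Cl2, NaHCO3, 0 °C) should epoxidise anti to the C8a methyl and give the C7–C8 epoxide F4; PhSeSePh/NaBH4 (EtOH, 0 °C to rt) should open it at C7 from the opposite face to give the hydroxy selenide F5; H2O2 (THF, 0 °C to rt) should give the selenoxide F6, which eliminates syn toward H-6 and away from the carbinol to give the C8 epimer F7. Dess–Martin oxidation should give the C8 enone F8, and Luche reduction (NaBH4, CeCl3·7H2O, MeOH, −40 °C), with hydride arriving anti to the C8a methyl, should return to the route at target 21.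

Step 14. What may go wrong is failure of the hindered tertiary hydroxyl to bind boron, so that hydride arrives externally under steric control and gives the C4 epimer or a mixture. The fallback accepts the external delivery and corrects C4 while installing the ester. It sets out from 17: NaBH4 (MeOH, −40 °C) should give mainly the C4-epimeric alcohol F9, and a Mitsunobu esterification with 4-methoxybenzoic acid (PPh3, diisopropyl azodicarboxylate, toluene, 0 °C to rt) should invert C4 and return to the route at anisoate 19, bypassing 18 and step 15.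

Further compounds
F1 | step 12 | tertiary β-hydroxy ketone, (4S,6S,7E,9E)-4-hydroxy-7-methyl-4-(propan-2-yl)-6-(triethylsilyloxy)undeca-7,9-dien-2-one | CC(=O)C[C@](O)(C(C)C)C[C@H](O[Si](CC)(CC)CC)/C(C)=C/C=C/C
F2 | step 12 | bis(triethylsilyl) ether, (4S,6S,7E,9E)-7-methyl-4-(propan-2-yl)-4,6-bis(triethylsilyloxy)undeca-7,9-dien-2-one | CC(=O)C[C@](O[Si](CC)(CC)CC)(C(C)C)C[C@H](O[Si](CC)(CC)CC)/C(C)=C/C=C/C
F3 | step 12 | chloromethyl ketone, (4S,6S,7E,9E)-1-chloro-7-methyl-4-(propan-2-yl)-4,6-bis(triethylsilyloxy)undeca-7,9-dien-2-one | ClCC(=O)C[C@](O[Si](CC)(CC)CC)(C(C)C)C[C@H](O[Si](CC)(CC)CC)/C(C)=C/C=C/C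
F4 | step 16 | C7–C8 epoxide of 19 (oxirane anti to the C8a methyl) | COc1ccc(C(=O)O[C@H]2C[C@@H](C)[C@H]4O[C@H]4[C@@]3(C)[C@@H](OC(C)=O)C[C@@](O)(C(C)C)[C@H]23)cc1
F5 | step 16 | hydroxy selenide (7-phenylselanyl cis to the C8a methyl, 8-hydroxy trans to it) | COc1ccc(C(=O)O[C@H]2C[C@@H](C)[C@H]([Se]c4ccccc4)[C@@H](O)[C@@]3(C)[C@@H](OC(C)=O)C[C@@](O)(C(C)C)[C@H]23)cc1
F6 | step 16 | selenoxide of F5 | COc1ccc(C(=O)O[C@H]2C[C@@H](C)[C@H]([Se](=O)c4ccccc4)[C@@H](O)[C@@]3(C)[C@@H](OC(C)=O)C[C@@](O)(C(C)C)[C@H]23)cc1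
F7 | step 16 | C8 epimer of 21, (1S,3R,3aS,4S,8R,8aS)-configured | COc1ccc(C(=O)O[C@H]2CC(C)=C[C@@H](O)[C@@]3(C)[C@@H](OC(C)=O)C[C@@](O)(C(C)C)[C@H]23)cc1
F8 | step 16 | C8 enone, (1S,3R,3aS,4S,8aR)-1-(acetyloxy)-3-hydroxy-6,8a-dimethyl-8-oxo-3-(propan-2-yl)-1,2,3,3a,4,5,8,8a-octahydroazulen-4-yl 4-methoxybenzoate | COc1ccc(C(=O)O[C@H]2CC(C)=CC(=O)[C@@]3(C)[C@@H](OC(C)=O)C[C@@](O)(C(C)C)[C@H]23)cc1
F9 | step 14 | C4-epimeric alcohol, (1S,3R,3aS,4R,6R,8aR)-3,4-dihydroxy-6,8a-dimethyl-3-(propan-2-yl)-1,2,3,3a,4,5,6,8a-octahydroazulen-1-yl acetate | O[C@@H]1C[C@@H](C)C=C[C@@]2(C)[C@@H](OC(C)=O)C[C@@](O)(C(C)C)[C@H]12
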